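**Retrosynthetic overview**

1. The strategy rests on ring A (C4a, C5, C6, C7, C8, C8a): a benzene with oxygens at C5 and C8 in a para relation, the acyl carbon on C6, hydrogen on C7, fused through C4a–C8a to the pyran ring whose C2 is the only stereocentre.
2. Late disconnections: C8–OH from C8–OMe (oxidation to the 5,8-quinone, then reduction); the chalcone Cα=Cβ bond by Claisen–Schmidt condensation with 4-hydroxybenzaldehyde; C3=C4 by dehydrogenation; the side-chain tertiary alcohol by alkene hydration; the C6 acetyl group from a C6 formyl acetal.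
3. Key disconnection: ring A is taken apart into a dihydropyranyl methoxycarbene complex of chromium, one CO ligand and 3,3-diethoxyprop-1-yne (bonds C7–C8, C5–C6 and C4a–C5).
4. The dihydropyran comes from (S)-linalool: the vinyl group is extended to a but-3-ynyl arm and the tertiary alcohol closes onto the alkyne terminus (O1–C8a).
5. Ring order: pyran ring first, ring A second; ring B arrives intact with the aldehyde.

Key step: step 8

Assumption: (S)-linalool is taken as purchasable in high enantiomeric purity. Its carbinol carbon becomes C2 of the target with the required (S) arrangement, and no later step touches it.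

**Route**

Step 1
Reactants: 1 (S)-linalool
Product: 2 triethyl{[(3S)-3,7-dimethylocta-1,6-dien-3-yl]oxy}silane
Conditions: TESOTf, 2,6-lutidine, CH2Cl2, −78 → 0 °C
Reagents that add atoms: triethylsilyl trifluoromethanesulfonate, CC[Si](CC)(CC)OS(=O)(=O)C(F)(F)F
Why: Silyl triflate silylation caps the hindered tertiary alcohol without touching the stereocentre, and the ether later prevents the alkoxide from closing an oxetane onto the iodide in step 4.

Step 2
Reactants: 2 triethyl{[(3S)-3,7-dimethylocta-1,6-dien-3-yl]oxy}silane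
Product: 4 (3S)-3,7-dimethyl-3-(triethylsilyloxy)oct-6-en-1-ol, via B-alkyl-9-BBN adduct 3 (not isolated)
Conditions: 9-BBN, THF, 0 °C → rt; then NaOH aq, H2O2, 0 °C → rt
Reagents that add atoms: hydrogen peroxide, OO (9-BBN, B1C2CCCC1CCC2, adds boron and its bicyclic frame to 3 only)
Why: Brown hydroboration–oxidation with the bulky 9-BBN is anti-Markovnikov and reacts far faster with the monosubstituted vinyl group than with the trisubstituted side-chain alkene, so only the terminal carbon is hydroxylated.

Step 3
Reactants: 4 (3S)-3,7-dimethyl-3-(triethylsilyloxy)oct-6-en-1-ol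
Product: 5 triethyl{[(3S)-1-iodo-3,7-dimethyloct-6-en-3-yl]oxy}silane
Conditions: PPh3, I2, imidazole, CH2Cl2, 0 °C → rt
Reagents that add atoms: iodine, II
Why: Appel-type iodination replaces the primary hydroxyl by SN2 at an unhindered CH2 under buffered conditions that a tertiary triethylsilyl ether and the alkene tolerate.

Step 4
Reactants: 5 triethyl{[(3S)-1-iodo-3,7-dimethyloct-6-en-3-yl]oxy}silane
Product: 6 triethyl{[(5S)-5,9-dimethyldec-8-en-1-yn-5-yl]oxy}silane
Conditions: LiC≡CH·H2NCH2CH2NH2, DMSO, 0 °C → rt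
Reagents that add atoms: lithium acetylide (ethylenediamine complex), [Li]C#C
Why: SN2 alkylation of lithium acetylide in DMSO is reliable for primary iodides, the carbon attacked is two bonds from the quaternary centre and so not neopentyl, and the silyl ether keeps the oxygen from competing.

Step 5
Reactants: 6 triethyl{[(5S)-5,9-dimethyldec-8-en-1-yn-5-yl]oxy}silane
Product: 7 (5S)-5,9-dimethyldec-8-en-1-yn-5-ol
Conditions: TBAF, THF, rt → 40 °C
Reagents that add atoms: none
Why: Fluoride-driven desilylation frees the tertiary alcohol and leaves the terminal alkyne and the alkene unchanged.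

Step 6
Reactants: 7 (5S)-5,9-dimethyldec-8-en-1-yn-5-ol
Product: 8 (2S)-2-methyl-2-(4-methylpent-3-en-1-yl)-3,4-dihydro-2H-pyran
Conditions: W(CO)6 (0.25 equiv), Et3N, THF, hν (350 nm), 60 °C
Reagents that add atoms: none
Why: Tungsten-catalysed alkynol cycloisomerisation passes through a tungsten vinylidene whose metal-bound carbon is attacked by the hydroxyl, so a pent-4-yn-1-ol closes in the endo sense to the six-membered enol ether with O bonded to the former alkyne terminus.

Step 7
Reactants: 8 (2S)-2-methyl-2-(4-methylpent-3-en-1-yl)-3,4-dihydro-2H-pyran; 9 chromium hexacarbonyl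
Product: 12 pentacarbonyl{methoxy[(6S)-6-methyl-6-(4-methylpent-3-en-1-yl)-5,6-dihydro-4H-pyran-2-yl]carbene}chromium, via 2-lithio dihydropyran 10 (not isolated), via lithium acylchromate 11 (not isolated)
Conditions: t-BuLi, THF/pentane, −78 → 0 °C; Cr(CO)6, THF, 0 °C → rt; Me3OBF4, CH2Cl2, 0 °C
Reagents that add atoms: trimethyloxonium tetrafluoroborate, C[O+](C)C.F[B-](F)(F)F (tert-butyllithium, [Li]C(C)(C)C, leaves lithium in 10 and 11 only)
Why: Oxygen-directed vinylic lithiation of the cyclic enol ether followed by the Fischer carbene synthesis (addition of the vinyllithium to a CO ligand of Cr(CO)6 and O-methylation of the acylate) is the standard entry to dihydropyranyl methoxycarbene complexes, and the isolated trisubstituted alkene is inert to these reagents.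

Step 8
Reactants: 12 pentacarbonyl{methoxy[(6S)-6-methyl-6-(4-methylpent-3-en-1-yl)-5,6-dihydro-4H-pyran-2-yl]carbene}chromium; 13 3,3-diethoxyprop-1-yne
Product: 15 (2S)-6-(diethoxymethyl)-8-methoxy-2-methyl-2-(4-methylpent-3-en-1-yl)chroman-5-ol, via tricarbonylchromium arene complex 14 (not isolated)
Conditions: 13 (1.5 equiv), THF, 50 °C, Ar; then air, daylight, EtOAc, rt; Et3N-treated silica
Reagents that add atoms: none
Why: Thermal loss of one CO from 12 opens a site for the alkyne, which inserts into the chromium–carbene bond so that its CH terminus bonds to the carbene carbon (C7–C8); CO insertion then gives a chromium-bound dienylketene whose ketene carbon becomes C5 and is bonded to C6. Ring A closes by 6π electrocyclisation of that dienylketene onto the former pyran C3 (C4a–C5), and enolisation gives the 4-methoxyphenol as its Cr(CO)3 complex 14, from which air removes the metal. The closest known reaction is the Dötz benzannulation of alkenyl(alkoxy)carbene complexes of zerovalent chromium with terminal alkynes, which includes dihydropyranyl carbenes that deliver chromans. No stereocentre is formed and C2 is a remote spectator. The step needs regiocontrol in the alkyne insertion, and the steric demand of the diethoxymethyl group keeps the substituted alkyne carbon away from the carbene carbon and hence next to the CO-derived C5, while an alkenyl rather than aryl carbene favours CO insertion and six-ring closure over five-ring by-products. The C5 phenol and the C8 methyl ether emerge differentiated, which the end game uses.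

Step 9
Reactants: 15 (2S)-6-(diethoxymethyl)-8-methoxy-2-methyl-2-(4-methylpent-3-en-1-yl)chroman-5-ol
Product: 16 (2S)-5-hydroxy-8-methoxy-2-methyl-2-(4-methylpent-3-en-1-yl)chroman-6-carbaldehyde
Conditions: PPTS (cat.), acetone/H2O, rt
Reagents that add atoms: water, O
Why: Mild acid-catalysed acetal hydrolysis is accelerated by the electron-rich ring and gives the hydrogen-bonded salicylaldehyde without affecting the chroman ether or the trisubstituted alkene.

Step 10
Reactants: 16 (2S)-5-hydroxy-8-methoxy-2-methyl-2-(4-methylpent-3-en-1-yl)chroman-6-carbaldehyde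
Product: 17 (2S)-6-(1-hydroxyethyl)-8-methoxy-2-methyl-2-(4-methylpent-3-en-1-yl)chroman-5-ol (both epimers at the carbinol carbon)
Conditions: MeMgBr (3 equiv), THF, −78 → 0 °C; NH4Cl aq
Reagents that add atoms: methylmagnesium bromide, C[Mg]Br
Why: Grignard addition to the aldehyde proceeds after the first equivalent has deprotonated the phenol, and the new carbinol stereocentre is uncontrolled but is erased by the oxidation in step 11.

Step 11
Reactants: 17 (2S)-6-(1-hydroxyethyl)-8-methoxy-2-methyl-2-(4-methylpent-3-en-1-yl)chroman-5-ol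
Product: 18 1-[(2S)-5-hydroxy-8-methoxy-2-methyl-2-(4-methylpent-3-en-1-yl)chroman-6-yl]ethanone
Conditions: MnO2 (activated, excess), CH2Cl2, rt
Reagents that add atoms: none
Why: Activated MnO2 oxidises benzylic alcohols selectively, ortho-hydroxybenzylic alcohols are good substrates, and anhydrous conditions leave the methyl ether and the isolated alkene intact.

Step 12
Reactants: 18 1-[(2S)-5-hydroxy-8-methoxy-2-methyl-2-(4-methylpent-3-en-1-yl)chroman-6-yl]ethanone
Product: 19 1-[(2S)-5-hydroxy-2-(4-hydroxy-4-methylpentyl)-8-methoxy-2-methylchroman-6-yl]ethanone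
Conditions: Co(acac)2 (0.2 equiv), PhSiH3, O2 (1 atm), i-PrOH, rt
Reagents that add atoms: dioxygen, O=O
Why: Mukaiyama hydration transfers a hydrogen atom from a cobalt hydride to the alkene to give the tertiary radical, which is trapped by O2 to give the Markovnikov tertiary alcohol; it is run here because the aryl ketone and the ketone-chelated phenol are tolerated whereas the later C3=C4 and enone double bonds would not be.

Step 13
Reactants: 19 1-[(2S)-5-hydroxy-2-(4-hydroxy-4-methylpentyl)-8-methoxy-2-methylchroman-6-yl]ethanone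
Product: 20 1-[(2S)-5-hydroxy-2-(4-hydroxy-4-methylpentyl)-8-methoxy-2-methyl-2H-chromen-6-yl]ethanone
Conditions: DDQ (1.2 equiv), 1,4-dioxane (dry), reflux
Reagents that add atoms: none
Why: DDQ dehydrogenation of chromans to 2H-chromenes removes hydride from benzylic C4, where the cation is stabilised by O1 and the C5 oxygen, then a proton from C3, and it is well known for 6-acyl-5-hydroxychromans.

Step 14
Reactants: 20 1-[(2S)-5-hydroxy-2-(4-hydroxy-4-methylpentyl)-8-methoxy-2-methyl-2H-chromen-6-yl]ethanone; 21 4-hydroxybenzaldehyde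
Product: 22 (E)-1-[(2S)-5-hydroxy-2-(4-hydroxy-4-methylpentyl)-8-methoxy-2-methyl-2H-chromen-6-yl]-3-(4-hydroxyphenyl)prop-2-en-1-one
Conditions: KOH (50% aq, excess), EtOH, rt, Ar; then 1 M HCl to pH 4, 0 °C
Reagents that add atoms: none
Why: Claisen–Schmidt condensation of the methyl ketone enolate with the non-enolisable aldehyde and E1cB loss of water gives the conjugated enone with the thermodynamically preferred E geometry, and excess base lets the unprotected phenols react as their phenoxides.

Step 15
Reactants: 22 (E)-1-[(2S)-5-hydroxy-2-(4-hydroxy-4-methylpentyl)-8-methoxy-2-methyl-2H-chromen-6-yl]-3-(4-hydroxyphenyl)prop-2-en-1-one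
Product: 24 (E)-1-[(2S)-5,8-dihydroxy-2-(4-hydroxy-4-methylpentyl)-2-methyl-2H-chromen-6-yl]-3-(4-hydroxyphenyl)prop-2-en-1-one, via chromene-5,8-dione 23 (not isolated)
Conditions: (NH4)2Ce(NO3)6 (2.1 equiv), MeCN/H2O, 0 °C, short; then Na2S2O4 aq, EtOAc, rt
Reagents that add atoms: water, O (the oxygen on C8)
Why: Oxidative demethylation of a 4-methoxyphenol by tetravalent cerium gives the para-quinone by attack of water at C8 and loss of methanol, ring A with three oxygen donors should be oxidised before the conjugated ring B phenol, and dithionite reduces the quinone back to the hydroquinone that is the target.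

**Compound list**

1 | (S)-linalool, (3S)-3,7-dimethylocta-1,6-dien-3-ol | CC(C)=CCC[C@@](O)(C)C=C | starting material
2 | triethyl{[(3S)-3,7-dimethylocta-1,6-dien-3-yl]oxy}silane | CC(C)=CCC[C@@](O[Si](CC)(CC)CC)(C)C=C | intermediate
3 | 9-[(3R)-3,7-dimethyl-3-(triethylsilyloxy)oct-6-en-1-yl]-9-borabicyclo[3.3.1]nonane (same spatial arrangement; the letter changes because boron ranks below carbon) | CC(C)=CCC[C@@](O[Si](CC)(CC)CC)(C)CCB1C2CCCC1CCC2 | intermediate (not isolated)
4 | (3S)-3,7-dimethyl-3-(triethylsilyloxy)oct-6-en-1-ol | CC(C)=CCC[C@@](O[Si](CC)(CC)CC)(C)CCO | intermediate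
5 | triethyl{[(3S)-1-iodo-3,7-dimethyloct-6-en-3-yl]oxy}silane | CC(C)=CCC[C@@](O[Si](CC)(CC)CC)(C)CCI | intermediate
6 | triethyl{[(5S)-5,9-dimethyldec-8-en-1-yn-5-yl]oxy}silane | CC(C)=CCC[C@@](O[Si](CC)(CC)CC)(C)CCC#C | intermediate
7 | (5S)-5,9-dimethyldec-8-en-1-yn-5-ol | CC(C)=CCC[C@@](O)(C)CCC#C | intermediate
8 | (2S)-2-methyl-2-(4-methylpent-3-en-1-yl)-3,4-dihydro-2H-pyran | CC(C)=CCC[C@@]1(C)CCC=CO1 | intermediate
9 | chromium hexacarbonyl, Cr(CO)6 | O=C=[Cr](=C=O)(=C=O)(=C=O)(=C=O)=C=O | starting material
10 | [(6S)-6-methyl-6-(4-methylpent-3-en-1-yl)-5,6-dihydro-4H-pyran-2-yl]lithium | CC(C)=CCC[C@@]1(C)CCC=C([Li])O1 | intermediate (not isolated)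
11 | lithium pentacarbonyl{[(6S)-6-methyl-6-(4-methylpent-3-en-1-yl)-5,6-dihydro-4H-pyran-2-yl]carbonyl}chromate (drawn as the O-lithio carbene form) | CC(C)=CCC[C@@]1(C)CCC=C(O1)C(O[Li])=[Cr](=C=O)(=C=O)(=C=O)(=C=O)=C=O | intermediate (not isolated)
12 | pentacarbonyl{methoxy[(6S)-6-methyl-6-(4-methylpent-3-en-1-yl)-5,6-dihydro-4H-pyran-2-yl]carbene}chromium | CC(C)=CCC[C@@]1(C)CCC=C(O1)C(OC)=[Cr](=C=O)(=C=O)(=C=O)(=C=O)=C=O | intermediate
13 | 3,3-diethoxyprop-1-yne | C#CC(OCC)OCC | starting material
14 | tricarbonyl(η6-arene)chromium complex of 15 (drawn as the arene plus the Cr(CO)3 fragment) | CC(C)=CCC[C@@]1(C)CCc2c(O)c(C(OCC)OCC)cc(OC)c2O1.O=C=[Cr](=C=O)=C=O | intermediate (not isolated)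
15 | (2S)-6-(diethoxymethyl)-8-methoxy-2-methyl-2-(4-methylpent-3-en-1-yl)chroman-5-ol | CC(C)=CCC[C@@]1(C)CCc2c(O)c(C(OCC)OCC)cc(OC)c2O1 | intermediate
16 | (2S)-5-hydroxy-8-methoxy-2-methyl-2-(4-methylpent-3-en-1-yl)chroman-6-carbaldehyde | CC(C)=CCC[C@@]1(C)CCc2c(O)c(C=O)cc(OC)c2O1 | intermediate
17 | (2S)-6-(1-hydroxyethyl)-8-methoxy-2-methyl-2-(4-methylpent-3-en-1-yl)chroman-5-ol, epimers at the carbinol carbon | CC(C)=CCC[C@@]1(C)CCc2c(O)c(C(C)O)cc(OC)c2O1 | intermediate
18 | 1-[(2S)-5-hydroxy-8-methoxy-2-methyl-2-(4-methylpent-3-en-1-yl)chroman-6-yl]ethanone | CC(C)=CCC[C@@]1(C)CCc2c(O)c(C(C)=O)cc(OC)c2O1 | intermediate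
19 | 1-[(2S)-5-hydroxy-2-(4-hydroxy-4-methylpentyl)-8-methoxy-2-methylchroman-6-yl]ethanone | CC(C)(O)CCC[C@@]1(C)CCc2c(O)c(C(C)=O)cc(OC)c2O1 | intermediate
20 | 1-[(2S)-5-hydroxy-2-(4-hydroxy-4-methylpentyl)-8-methoxy-2-methyl-2H-chromen-6-yl]ethanone | CC(C)(O)CCC[C@@]1(C)C=Cc2c(O)c(C(C)=O)cc(OC)c2O1 | intermediate
21 | 4-hydroxybenzaldehyde | O=Cc1ccc(O)cc1 | starting material
22 | (E)-1-[(2S)-5-hydroxy-2-(4-hydroxy-4-methylpentyl)-8-methoxy-2-methyl-2H-chromen-6-yl]-3-(4-hydroxyphenyl)prop-2-en-1-one | CC(C)(O)CCC[C@@]1(C)C=Cc2c(O)c(C(=O)/C=C/c3ccc(O)cc3)cc(OC)c2O1 | intermediate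
23 | (2S)-2-(4-hydroxy-4-methylpentyl)-6-[(E)-3-(4-hydroxyphenyl)prop-2-enoyl]-2-methyl-2H-chromene-5,8-dione | CC(C)(O)CCC[C@@]1(C)C=CC2=C(O1)C(=O)C=C(C(=O)/C=C/c3ccc(O)cc3)C2=O | intermediate (not isolated)
24 | (E)-1-[(2S)-5,8-dihydroxy-2-(4-hydroxy-4-methylpentyl)-2-methyl-2H-chromen-6-yl]-3-(4-hydroxyphenyl)prop-2-en-1-one (CNP0322520.1) | CC(C)(O)CCC[C@@]1(C)C=Cc2c(O)c(C(=O)/C=C/c3ccc(O)cc3)cc(O)c2O1 | target

**Totals**

Total step count: 15.
Longest linear sequence: 15 steps (1 → 24); 9, 13 and 21 enter as purchased.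

**Steps most likely to fail**

Step 15. The oxidation may not stop at ring A: tetravalent cerium could also attack the ring B phenol or the C3=C4 double bond, and the acylquinone could add water before it is reduced. The fallback moves the methyl-to-hydrogen exchange ahead of the condensation and carries acid-labile ethers instead. It sets out from 20. Treatment with (NH4)2Ce(NO3)6 in MeCN/H2O at 0 °C should give 6-acetyl-2-(4-hydroxy-4-methylpentyl)-2-methyl-2H-chromene-5,8-dione F1, which Na2S2O4 reduces in the same flask to 1-[(2S)-5,8-dihydroxy-2-(4-hydroxy-4-methylpentyl)-2-methyl-2H-chromen-6-yl]ethanone F2. MOMCl with K2CO3 in acetone should etherify only the non-chelated C8 hydroxyl and give the 8-(methoxymethoxy) ketone F3. In parallel, 21 with MOMCl and i-Pr2NEt gives 4-(methoxymethoxy)benzaldehyde F4. Claisen–Schmidt condensation of F3 with F4 (KOH, EtOH) should give the bis(methoxymethyl) chalcone F5, and 3 M HCl in MeOH at rt removes both acetals and comes back to the route at 24.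

Step 8. The acetal may ionise at the chromium-bound benzylic carbon (helped by the ortho phenol) and lose ethanol, or CO insertion may be incomplete and lead to five-membered ring closure. The fallback keeps the benzannulation but changes the alkyne to one without an ionisable acetal, which already carries both carbons of the acetyl group. It sets out from 12. Heating 12 with racemic tert-butyldimethyl(but-3-yn-2-yloxy)silane F6 in THF at 50 °C, then air, should give (2S)-6-[1-(tert-butyldimethylsilyloxy)ethyl]-8-methoxy-2-methyl-2-(4-methylpent-3-en-1-yl)chroman-5-ol F7 with the same regiochemistry. TBAF buffered with AcOH in THF then removes the silyl group and comes back to the route at 17, so steps 9 and 10 are not needed.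

Step 6. The hindered tertiary alcohol may add slowly, or the alkyne may be attacked directly in the exo sense to give the five-membered exocyclic enol ether. The fallback builds the enol ether by hydration and dehydration instead of cycloisomerisation. It sets out from 7. Anti-Markovnikov hydration of the terminal alkyne (CpRu(NCMe)3PF6 with 5,5'-bis(trifluoromethyl)-2,2'-bipyridine, aqueous NMP) should give the δ-hydroxy aldehyde, which closes to the lactol (6R)-6-methyl-6-(4-methylpent-3-en-1-yl)tetrahydro-2H-pyran-2-ol F8 (anomer mixture; same spatial arrangement at the quaternary carbon, the letter changes with the ranking). MsCl and Et3N in CH2Cl2, 0 °C → reflux, eliminate the anomeric hydroxyl and come back to the route at 8.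

**Further compounds**

F1 | step 15 | (2S)-6-acetyl-2-(4-hydroxy-4-methylpentyl)-2-methyl-2H-chromene-5,8-dione | CC(C)(O)CCC[C@@]1(C)C=CC2=C(O1)C(=O)C=C(C(C)=O)C2=O
F2 | step 15 | 1-[(2S)-5,8-dihydroxy-2-(4-hydroxy-4-methylpentyl)-2-methyl-2H-chromen-6-yl]ethanone | CC(C)(O)CCC[C@@]1(C)C=Cc2c(O)c(C(C)=O)cc(O)c2O1
F3 | step 15 | 1-[(2S)-5-hydroxy-2-(4-hydroxy-4-methylpentyl)-8-(methoxymethoxy)-2-methyl-2H-chromen-6-yl]ethanone | CC(C)(O)CCC[C@@]1(C)C=Cc2c(O)c(C(C)=O)cc(OCOC)c2O1
F4 | step 15 | 4-(methoxymethoxy)benzaldehyde | COCOc1ccc(C=O)cc1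
F5 | step 15 | (E)-1-[(2S)-5-hydroxy-2-(4-hydroxy-4-methylpentyl)-8-(methoxymethoxy)-2-methyl-2H-chromen-6-yl]-3-[4-(methoxymethoxy)phenyl]prop-2-en-1-one | CC(C)(O)CCC[C@@]1(C)C=Cc2c(O)c(C(=O)/C=C/c3ccc(OCOC)cc3)cc(OCOC)c2O1
F6 | step 8 | tert-butyldimethyl(but-3-yn-2-yloxy)silane, racemic | C#CC(C)O[Si](C)(C)C(C)(C)C
F7 | step 8 | (2S)-6-[1-(tert-butyldimethylsilyloxy)ethyl]-8-methoxy-2-methyl-2-(4-methylpent-3-en-1-yl)chroman-5-ol, epimers at the silyloxy carbon | CC(C)=CCC[C@@]1(C)CCc2c(O)c(C(C)O[Si](C)(C)C(C)(C)C)cc(OC)c2O1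
F8 | step 6 | (6R)-6-methyl-6-(4-methylpent-3-en-1-yl)tetrahydro-2H-pyran-2-ol, anomer mixture | CC(C)=CCC[C@@]1(C)CCCC(O)O1
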